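The route rests on disconnecting the bond between the lactam β-carbon (C11) and the gem-dimethyl carbon (C15), which is shared by the cyclohexene ring and the twelve-membered ring. A quaternary CMe2 carbon on an sp2 carbon is the retron of a reductive Heck reaction of an isopropenyl group: step 13 lets a tetramic-acid-derived enol triflate at C11 add 6-exo across the C1 isopropenyl group, and formate reduces the β-hydrogen-free neopentylpalladium to the second methyl. One transannular operation thus turns a fourteen-membered cembrane-type carbocycle, assembled from (R)-limonene oxide and an (R)-amino acid by reductive alkylation and boron macro-aldol, into the bicyclo[9.3.1] verticillane core.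

Key step: step 13

Numbering used below: C1 ring CH next to C15; C2, C3 methylenes; C4 carbon bearing the exocyclic methylene; C5 methylene; C6 acetoxy carbon; C7=C8 trisubstituted alkene (methyl on C8); C9 methylene; C10 N-bearing carbon; C11=C12 lactam alkene (C12 next to the carbonyl C20); C13, C14 methylenes; C15 gem-dimethyl carbon.

Assumption: one enantiomer of Ipc2BCl is taken to direct a methyl ketone enol borinate to the Si face of the aldehyde, which gives 6S; that enantiomer is chosen by trial.

Step 1
Reactants: 1 (+)-limonene oxide (4R, commercial cis/trans mixture)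
Product: 3 (3R)-6-oxo-3-(prop-1-en-2-yl)heptanal, via limonene-1,2-diol 2 (not isolated)
Conditions: H5IO6, THF/H2O, 0 °C to rt
Reagents that add atoms: water, O
Why: Acid-mediated epoxide hydrolysis followed by periodate glycol cleavage (Malaprade reaction) should converge both epoxide diastereomers on one keto aldehyde, the limonene stereocenter being untouched and becoming C1.

Step 2
Reactants: 4 (tert-butyldimethylsilyloxy)acetaldehyde; 5 2-(triphenylphosphoranylidene)propanal
Product: 6 (2E)-4-(tert-butyldimethylsilyloxy)-2-methylbut-2-enal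
Conditions: toluene, 80 °C
Reagents that add atoms: none
Why: Wittig olefination with a formyl-stabilized ylide should be E-selective, which fixes the C7=C8 geometry (C6 trans to the future C9).

Step 3
Reactants: 6 (2E)-4-(tert-butyldimethylsilyloxy)-2-methylbut-2-enal; 7 methyl 2-(tert-butoxycarbonylamino)-2-(dimethoxyphosphoryl)acetate
Product: 8 methyl (2Z,4E)-2-(tert-butoxycarbonylamino)-6-(tert-butyldimethylsilyloxy)-4-methylhexa-2,4-dienoate
Conditions: DBU, CH2Cl2, 0 °C to rt
Reagents that add atoms: none
Why: Horner–Wadsworth–Emmons olefination of a phosphonoglycinate with an enal should give the (Z)-dehydroamino ester with the existing alkene geometry retained.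

Step 4
Reactants: 8 methyl (2Z,4E)-2-(tert-butoxycarbonylamino)-6-(tert-butyldimethylsilyloxy)-4-methylhexa-2,4-dienoate
Product: 9 methyl (2R,4E)-2-(tert-butoxycarbonylamino)-6-(tert-butyldimethylsilyloxy)-4-methylhex-4-enoate
Conditions: [Rh(COD)((R,R)-Et-DuPhos)]OTf (1 mol %), H2 (5 bar), MeOH, rt
Reagents that add atoms: none
Why: Rhodium–bisphospholane asymmetric hydrogenation of the chelating enamide should reduce only the α,β-double bond of the dienamide and set C10 as R under control of the (R,R)-ligand, the non-chelating trisubstituted alkene being left intact.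

Step 5
Reactants: 9 methyl (2R,4E)-2-(tert-butoxycarbonylamino)-6-(tert-butyldimethylsilyloxy)-4-methylhex-4-enoate
Product: 10 (2R,4E)-2-(tert-butoxycarbonylamino)-6-(tert-butyldimethylsilyloxy)-4-methylhex-4-enoic acid
Conditions: LiOH, THF/H2O, 0 °C; then 1 M HCl to pH 4, 0 °C
Reagents that add atoms: lithium hydroxide (LiOH), [Li+].[OH-]
Why: Saponification of the methyl ester at low temperature should leave the carbamate, the silyl ether and the α-stereocenter unchanged.

Step 6
Reactants: 10 (2R,4E)-2-(tert-butoxycarbonylamino)-6-(tert-butyldimethylsilyloxy)-4-methylhex-4-enoic acid; 11 Meldrum's acid (2,2-dimethyl-1,3-dioxane-4,6-dione)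
Product: 13 tert-butyl (2R)-2-[(2E)-4-(tert-butyldimethylsilyloxy)-2-methylbut-2-en-1-yl]-3,5-dioxopyrrolidine-1-carboxylate (N-Boc tetramic acid), via acyl Meldrum's acid 12 (not isolated)
Conditions: EDC·HCl, DMAP, CH2Cl2, 0 °C to rt; wash with aqueous KHSO4; then EtOAc, reflux
Reagents that add atoms: none
Why: Carbodiimide C-acylation of Meldrum's acid and thermal cycloreversion to an acylketene that is trapped by the carbamate nitrogen (tetramic acid synthesis from N-protected amino acids) should give the pyrrolidine-2,4-dione with C10 retained.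

Step 7
Reactants: 13 N-Boc tetramic acid; 3 (3R)-6-oxo-3-(prop-1-en-2-yl)heptanal
Product: 15 tert-butyl (5R)-5-[(2E)-4-(tert-butyldimethylsilyloxy)-2-methylbut-2-en-1-yl]-4-hydroxy-2-oxo-3-[(3S)-6-oxo-3-(prop-1-en-2-yl)heptyl]-2,5-dihydro-1H-pyrrole-1-carboxylate (enol form; side-chain stereocenter spatially as in 3), via 3-alkylidene tetramic acid 14 (not isolated)
Conditions: Hantzsch ester, L-proline (5 mol %), CH2Cl2, rt, slow addition of 3
Reagents that add atoms: none
Why: Knoevenagel condensation of the acidic ring methylene with the aldehyde (the methyl ketone is far less electrophilic) and in situ Hantzsch ester transfer hydrogenation of the alkylidene (organocatalytic reductive alkylation) should form the C12–C13 bond without creating a stereocenter.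

Step 8
Reactants: 15 3-alkyl tetramic acid
Product: 16 tert-butyl (5R)-5-[(2E)-4-(tert-butyldimethylsilyloxy)-2-methylbut-2-en-1-yl]-2-oxo-3-[(3S)-6-oxo-3-(prop-1-en-2-yl)heptyl]-4-(trifluoromethylsulfonyloxy)-2,5-dihydro-1H-pyrrole-1-carboxylate
Conditions: Tf2O, Et3N, CH2Cl2, −78 °C
Reagents that add atoms: trifluoromethanesulfonic anhydride, O=S(=O)(OS(=O)(=O)C(F)(F)F)C(F)(F)F
Why: O-Sulfonylation of the vinylogous acid at the 4-oxygen should give the enol triflate and removes the acidic, nucleophilic tetramic acid function before the aldehyde is unmasked.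

Step 9
Reactants: 16 enol triflate silyl ether
Product: 17 tert-butyl (5R)-5-[(2E)-4-hydroxy-2-methylbut-2-en-1-yl]-2-oxo-3-[(3S)-6-oxo-3-(prop-1-en-2-yl)heptyl]-4-(trifluoromethylsulfonyloxy)-2,5-dihydro-1H-pyrrole-1-carboxylate
Conditions: HF·pyridine, pyridine/THF, 0 °C to rt
Reagents that add atoms: none
Why: Buffered fluoride desilylation should free the primary allylic alcohol without touching the triflate, the carbamate or the ketone.

Step 10
Reactants: 17 allylic alcohol
Product: 18 tert-butyl (5R)-5-[(2E)-2-methyl-4-oxobut-2-en-1-yl]-2-oxo-3-[(3S)-6-oxo-3-(prop-1-en-2-yl)heptyl]-4-(trifluoromethylsulfonyloxy)-2,5-dihydro-1H-pyrrole-1-carboxylate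
Conditions: MnO2 (activated, excess), CH2Cl2, rt
Reagents that add atoms: none
Why: Allylic oxidation on MnO2 is neutral and should give the (E)-enal without isomerizing the trisubstituted alkene.

Step 11
Reactants: 18 keto enal
Product: 21 fourteen-membered carbocyclic β-hydroxy ketone (6S,10R; C1 spatially as in 3; C4 ketone, C6 hydroxyl, (7E)-alkene, C11 triflate, N-Boc lactam bridging C10 and C12, isopropenyl on C1), via enol diisopinocampheylborinate 19 (not isolated), via boron aldolate 20 (not isolated)
Conditions: Ipc2BCl (whichever enantiomer gives the 6S product), Et3N, Et2O, slow addition of 18 to 2 mM final concentration, −20 °C; then MeOH, pH 7 buffer, H2O2, 0 °C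
Reagents that add atoms: none
Why: Regioselective boron enolization on the methyl side and intramolecular addition to the enal through a cyclic boron transition state under high dilution (Paterson aldol run as a macro-aldolization) should close the fourteen-membered ring, the Ipc ligands directing attack to the Si face of the aldehyde and setting C6 as S.

Step 12
Reactants: 21 macrocyclic β-hydroxy ketone
Product: 22 fourteen-membered triene alcohol (1R,6S,10R; exocyclic methylene on C4, C6 hydroxyl, (7E)-alkene, C11 triflate, N-Boc lactam, isopropenyl on C1)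
Conditions: Zn, CH2Br2, TiCl4 (reagent preformed in THF), CH2Cl2, 0 °C to rt
Reagents that add atoms: dibromomethane, BrCBr
Why: Takai–Lombardo methylenation with the non-basic zinc/titanium methylene reagent should convert the ketone to the exocyclic alkene without retro-aldol or β-elimination, leaving the triflate, carbamate and lactam carbonyls.

Step 13
Reactants: 22 macrocyclic enol triflate bearing the C1 isopropenyl group
Product: 23 N-Boc O-deacetyl cespitulactam E (1R,6S,10R; bicyclo[9.3.1] core with fused N-Boc lactam, free C6 hydroxyl)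
Conditions: Pd(OAc)2 (10 mol %), PPh3 (25 mol %), HCO2Na, Et4NCl, DMF, 60 °C
Reagents that add atoms: none
Why: Zerovalent palladium inserts into the C11–OTf bond of the vinylogous acyl triflate, the alkenyl–palladium bond adds syn across the isopropenyl C15=CH2 bond with C–C formation at the internal carbon C15, and the resulting neopentyl-type alkylpalladium, which has no β-hydrogen because C15 is quaternary, exchanges its counter-ion for formate, loses CO2 and reductively eliminates C–H to give the second methyl group. The closest known reaction type is the reductive Heck cyclization (Heck cyclization with formate hydride capture) used to build gem-dimethyl quaternary carbons from methallyl-type alkenes and aryl or alkenyl (pseudo)halides. The six-membered ring (C11, C12, C13, C14, C1, C15) closes in the 6-exo-trig mode, and because C11 and C1 are already members of the fourteen-membered carbocycle the same bond creates the twelve-membered ring and thus the bicyclo[9.3.1] core. No new stereocenter arises (C15 carries two methyls, C11 stays sp2); C1, C6 and C10 are spectators, and weakly basic formate at moderate temperature is chosen so that the C10–H position does not epimerize. The step needs exo over 7-endo regioselectivity, selection of one of three alkenes and carbopalladation faster than formate reduction of the alkenylpalladium: the three-atom tether C12–C13–C14 lets only the isopropenyl group be reached in a small-ring exo mode (C4=CH2 and C7=C8 would need ten-membered or four-membered closures), chloride from Et4NCl keeps the alkenylpalladium neutral and slow to bind formate, and sparingly soluble HCO2Na keeps the hydride donor concentration low.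

Step 14
Reactants: 23 N-Boc O-deacetyl cespitulactam E
Product: 24 N-Boc cespitulactam E
Conditions: Ac2O, pyridine, DMAP (cat.), CH2Cl2, 0 °C to rt
Reagents that add atoms: acetic anhydride, CC(=O)OC(C)=O
Why: DMAP-catalyzed acylation should esterify the secondary allylic alcohol with retention at C6; it is placed after the palladium step so that no ionizable allylic acetate meets zerovalent palladium and formate.

Step 15
Reactants: 24 N-Boc cespitulactam E
Product: 25 cespitulactam E
Conditions: Mg(ClO4)2 (20 mol %), MeCN, 50 °C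
Reagents that add atoms: none
Why: Mild Lewis-acid-catalyzed cleavage of the acyl-activated N-Boc group should free the lactam N–H without ionizing the allylic acetate or moving the exocyclic alkene.

Compound list
1 | (+)-limonene oxide (4R, cis/trans mixture) | C=C(C)[C@@H]1CCC2(C)OC2C1 | starting material
2 | (4R)-p-menth-8-ene-1,2-diol | C=C(C)[C@@H]1CCC(C)(O)C(O)C1 | intermediate
3 | (3R)-6-oxo-3-(prop-1-en-2-yl)heptanal | CC(=O)CC[C@H](CC=O)C(C)=C | intermediate
4 | (tert-butyldimethylsilyloxy)acetaldehyde | CC(C)(C)[Si](C)(C)OCC=O | starting material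
5 | 2-(triphenylphosphoranylidene)propanal | CC(C=O)=P(c1ccccc1)(c1ccccc1)c1ccccc1 | starting material
6 | (2E)-4-(tert-butyldimethylsilyloxy)-2-methylbut-2-enal | CC(C)(C)[Si](C)(C)OC/C=C(\C)C=O | intermediate
7 | methyl 2-(tert-butoxycarbonylamino)-2-(dimethoxyphosphoryl)acetate (racemic) | COC(=O)C(NC(=O)OC(C)(C)C)P(=O)(OC)OC | starting material
8 | methyl (2Z,4E)-2-(Boc-amino)-6-(TBS-oxy)-4-methylhexa-2,4-dienoate | COC(=O)/C(NC(=O)OC(C)(C)C)=C/C(C)=C/CO[Si](C)(C)C(C)(C)C | intermediate
9 | methyl (2R,4E)-2-(Boc-amino)-6-(TBS-oxy)-4-methylhex-4-enoate | COC(=O)[C@@H](C/C(C)=C/CO[Si](C)(C)C(C)(C)C)NC(=O)OC(C)(C)C | intermediate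
10 | (2R,4E)-2-(Boc-amino)-6-(TBS-oxy)-4-methylhex-4-enoic acid | CC(C)(C)OC(=O)N[C@H](C/C(C)=C/CO[Si](C)(C)C(C)(C)C)C(=O)O | intermediate
11 | Meldrum's acid | CC1(C)OC(=O)CC(=O)O1 | starting material
12 | 5-acyl Meldrum's acid from 10 | CC(C)(C)OC(=O)N[C@H](C/C(C)=C/CO[Si](C)(C)C(C)(C)C)C(=O)C1C(=O)OC(C)(C)OC1=O | intermediate
13 | tert-butyl (2R)-2-[(2E)-4-(TBS-oxy)-2-methylbut-2-en-1-yl]-3,5-dioxopyrrolidine-1-carboxylate | CC(C)(C)OC(=O)N1C(=O)CC(=O)[C@H]1C/C(C)=C/CO[Si](C)(C)C(C)(C)C | intermediate
14 | 3-alkylidene tetramic acid (Knoevenagel adduct of 13 and 3) | CC(C)(C)OC(=O)N1C(=O)C(=CC[C@@H](CCC(C)=O)C(C)=C)C(=O)[C@H]1C/C(C)=C/CO[Si](C)(C)C(C)(C)C | intermediate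
15 | 3-alkyl tetramic acid, enol form (5R; side chain 3S) | CC(C)(C)OC(=O)N1C(=O)C(CC[C@@H](CCC(C)=O)C(C)=C)=C(O)[C@H]1C/C(C)=C/CO[Si](C)(C)C(C)(C)C | intermediate
16 | 4-triflyloxy pyrrolinone silyl ether | CC(C)(C)OC(=O)N1C(=O)C(CC[C@@H](CCC(C)=O)C(C)=C)=C(OS(=O)(=O)C(F)(F)F)[C@H]1C/C(C)=C/CO[Si](C)(C)C(C)(C)C | intermediate
17 | 4-triflyloxy pyrrolinone allylic alcohol | CC(C)(C)OC(=O)N1C(=O)C(CC[C@@H](CCC(C)=O)C(C)=C)=C(OS(=O)(=O)C(F)(F)F)[C@H]1C/C(C)=C/CO | intermediate
18 | 4-triflyloxy pyrrolinone keto enal | CC(C)(C)OC(=O)N1C(=O)C(CC[C@@H](CCC(C)=O)C(C)=C)=C(OS(=O)(=O)C(F)(F)F)[C@H]1C/C(C)=C/C=O | intermediate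
19 | enol diisopinocampheylborinate of 18 (the SMILES of 19 and 20 omit the stereocenters of the Ipc groups) | CC(C)(C)OC(=O)N1C(=O)C(CC[C@@H](CCC(=C)OB(C2CC3CC(C2C)C3(C)C)C2CC3CC(C2C)C3(C)C)C(C)=C)=C(OS(=O)(=O)C(F)(F)F)[C@H]1C/C(C)=C/C=O | intermediate
20 | macrocyclic boron aldolate | CC(C)(C)OC(=O)N1C(=O)C2=C(OS(=O)(=O)C(F)(F)F)[C@H]1C/C(C)=C/[C@@H](OB(C3CC4CC(C3C)C4(C)C)C3CC4CC(C3C)C4(C)C)CC(=O)CC[C@H](CC2)C(C)=C | intermediate
21 | fourteen-membered β-hydroxy ketone (6S,10R) | CC(C)(C)OC(=O)N1C(=O)C2=C(OS(=O)(=O)C(F)(F)F)[C@H]1C/C(C)=C/[C@@H](O)CC(=O)CC[C@H](CC2)C(C)=C | intermediate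
22 | fourteen-membered triene alcohol with C11 triflate (1R,6S,10R) | CC(C)(C)OC(=O)N1C(=O)C2=C(OS(=O)(=O)C(F)(F)F)[C@H]1C/C(C)=C/[C@@H](O)CC(=C)CC[C@H](CC2)C(C)=C | intermediate
23 | N-Boc O-deacetyl cespitulactam E (1R,6S,10R) | C=C1CC[C@@H]2CCC3=C([C@@H](C/C(C)=C/[C@@H](O)C1)N(C(=O)OC(C)(C)C)C3=O)C2(C)C | intermediate
24 | N-Boc cespitulactam E | C=C1CC[C@@H]2CCC3=C([C@@H](C/C(C)=C/[C@@H](OC(C)=O)C1)N(C(=O)OC(C)(C)C)C3=O)C2(C)C | intermediate
25 | cespitulactam E | C=C1CC[C@@H]2CCC3=C([C@@H](C/C(C)=C/[C@@H](OC(C)=O)C1)NC3=O)C2(C)C | target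

Total step count: 15. Longest linear sequence: 14 steps (steps 2 to 15, from 4 and 5 to 25); step 1 runs in parallel.

Steps most likely to fail

Step 11 (macro-aldol). The reagent may give poor facial selectivity at the aldehyde inside the macrocyclic transition state, and the boron Lewis acid with amine may erode C10 or favour oligomers. The fallback sets out from 18 and comes back at 22; it separates ring closure from control of C6. Cyclization with achiral Cy2BCl/Et3N under the same dilution should give the C6-epimeric hydroxy ketone F5. Zn/CH2Br2/TiCl4 methylenation should give the epimeric allylic alcohols F6, and MnO2 should oxidize both epimers to the single macrocyclic enone F7. Corey–Bakshi–Shibata reduction with the (R)-methyl oxazaborolidine and catecholborane at −78 °C, the alkenyl group acting as the large substituent, should then deliver the 6S alcohol 22.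

Step 13 (transannular reductive Heck). The alkenylpalladium may be reduced by formate before the transannular carbopalladation takes place, or C10 may epimerize on long heating. The fallback sets out from 16 and comes back at 23; it inverts the order of ring formation. The same Pd(OAc)2/PPh3/HCO2Na reductive Heck cyclization is run on the open-chain triflate 16, where the 6-exo closure has no macrocyclic constraint, to give the bicyclic lactam silyl ether F1. HF·pyridine should give the allylic alcohol F2 and MnO2 the enal F3. The Ipc2BCl macro-aldol, with the reagent enantiomer chosen to give 6S, then closes the twelve-membered ring to the hydroxy ketone F4, and Zn/CH2Br2/TiCl4 methylenation of F4 should give 23.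

Step 12 (methylenation). The free β-hydroxy ketone may undergo retro-aldol cleavage or β-elimination, or the carbamate may be lost, under the Lewis-acidic zinc/titanium reagent. The fallback sets out from 21 and comes back at 22; it masks the hydroxyl and uses a titanium alkylidene instead. TESOTf/2,6-lutidine should give the triethylsilyl ether F8, the Tebbe reagent Cp2Ti(μ-Cl)(μ-CH2)AlMe2 in THF/pyridine at −40 °C should methylenate the ketone to the silyl ether F9, and HF·pyridine should return the alcohol 22.

Further compounds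
F1 | step 13 | bicyclic N-Boc lactam silyl ether (reductive Heck product of 16) | CC(=O)CC[C@@H]1CCC2=C([C@@H](C/C(C)=C/CO[Si](C)(C)C(C)(C)C)N(C(=O)OC(C)(C)C)C2=O)C1(C)C
F2 | step 13 | bicyclic N-Boc lactam allylic alcohol | CC(=O)CC[C@@H]1CCC2=C([C@@H](C/C(C)=C/CO)N(C(=O)OC(C)(C)C)C2=O)C1(C)C
F3 | step 13 | bicyclic N-Boc lactam keto enal | CC(=O)CC[C@@H]1CCC2=C([C@@H](C/C(C)=C/C=O)N(C(=O)OC(C)(C)C)C2=O)C1(C)C
F4 | step 13 | N-Boc O-deacetyl 4-oxo analogue of 23 (C4 ketone in place of the exocyclic methylene) | O=C1CC[C@@H]2CCC3=C([C@@H](C/C(C)=C/[C@@H](O)C1)N(C(=O)OC(C)(C)C)C3=O)C2(C)C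
F5 | step 11 | C6-epimeric fourteen-membered β-hydroxy ketone | CC(C)(C)OC(=O)N1C(=O)C2=C(OS(=O)(=O)C(F)(F)F)[C@H]1C/C(C)=C/C(O)CC(=O)CC[C@H](CC2)C(C)=C
F6 | step 11 | C6-epimeric fourteen-membered triene alcohol | CC(C)(C)OC(=O)N1C(=O)C2=C(OS(=O)(=O)C(F)(F)F)[C@H]1C/C(C)=C/C(O)CC(=C)CC[C@H](CC2)C(C)=C
F7 | step 11 | fourteen-membered C6 enone | CC(C)(C)OC(=O)N1C(=O)C2=C(OS(=O)(=O)C(F)(F)F)[C@H]1C/C(C)=C/C(=O)CC(=C)CC[C@H](CC2)C(C)=C
F8 | step 12 | triethylsilyl ether of 21 | CC(C)(C)OC(=O)N1C(=O)C2=C(OS(=O)(=O)C(F)(F)F)[C@H]1C/C(C)=C/[C@@H](O[Si](CC)(CC)CC)CC(=O)CC[C@H](CC2)C(C)=C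
F9 | step 12 | triethylsilyl ether of 22 | CC(C)(C)OC(=O)N1C(=O)C2=C(OS(=O)(=O)C(F)(F)F)[C@H]1C/C(C)=C/[C@@H](O[Si](CC)(CC)CC)CC(=C)CC[C@H](CC2)C(C)=C
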